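(The data are simulated with made-up constants; the scatter is artificial.)

In alpha, product plus starting material stays near the whole charge. Alpha reads 99.5% at 4.00 d, and at 6.00 d its starting material reads 0%. So alpha's charge goes over to product, which reads 96.9% at that last reading. Oak and elm hold 1.20 equivalents of solid reagent, more than the starting material. The question is how fast they approach that end.

| flask | starting material | solid reagent | free catalyst | temperature | remark | time |
|---|---|---|---|---|---|---|
| alpha | 0.050 M | 0.084 M | 1.6 mM | 84 °C | run made earlier |  |
| delta | 0.050 M | 0.13 M | 1.6 mM | 92 °C | run made earlier |  |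
| oak | 0.050 M | 0.0600 M | 1.6 mM | 95 °C |  | 3.0 d |
| elm | 0.050 M | 0.0600 M | 1.6 mM | 80 °C |  | 3.0 d |

| run | time / d | product / % | starting material / % |
|---|---|---|---|
| alpha | 0.625 | 12.7 | 84.8 |
| alpha | 2.00 | 40.8 | 55.1 |
| alpha | 4.00 | 80.8 | 18.7 |
| alpha | 6.00 | 96.9 | 0 |
| delta | 0.417 | 7.0 | 87.0 |
| delta | 1.25 | 25.1 | 72.1 |
| delta | 2.50 | 51.1 | 46.8 |
| delta | 4.00 | 82.6 | 18.7 |

(each reading ± 1 percentage point)

- given per volume of solution although it is solid: solid reagent
- at the start none of the solid reagent is in solution

- the flask with the highest amount of product, in percent of the starting material charged ("all alike" if they lie within 1.5 percentage points) (oak / elm / all alike)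
- final product, as a percentage of the starting material charged, in oak
- final product, as a percentage of the starting material charged, in elm

Two chemists dispute this. The second holds that decay is first order in starting material and that temperature sets the constant. Alpha's first reading gives her 0.264 d⁻¹. That means about 54.7% at 3.0 d at alpha's temperature, with oak above it and elm below.

The first chemist answers that her constant drifts. Alpha's reading at 4.00 d gives 0.419 d⁻¹, larger than the first. Product, he says, grows along a straight line. Alpha gives 0.202 d⁻¹ up to 4.00 d. Delta, hotter and with more solid reagent, gives 0.206 d⁻¹ up to 4.00 d. This number is the pace, the fraction of the charge turned into product per day. He carries alpha's pace unchanged to both flasks and gets 60.6% at 3.0 d.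

The forecast stands on his side, with 61% for oak, 60% for elm and all alike. Its ground: “Neither run slows as starting material falls, so the rate is zero order in it.”

The simulation gives 60.8% in oak and 60.6% in elm, so the answer is all alike, and the pace stands.

    starting material + free catalyst → catalyst intermediate A (k = 0.540 M⁻¹ min⁻¹, Ea = 72.0 kJ mol⁻¹)
    coupling partner + catalyst intermediate A → catalyst intermediate B (k = 80.0 M⁻¹ min⁻¹, Ea = 61.0 kJ mol⁻¹)
    catalyst intermediate B → free catalyst + product (k = 2.20 min⁻¹, Ea = 94.0 kJ mol⁻¹)
    solid reagent ⇌ coupling partner, rate k4*(cs4 - [coupling partner]) while solid is left; crystals form when [coupling partner] > cs4 (solubility = 47.0 mM, k = 1.50 × 10⁻⁴ min⁻¹)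
    (constants at 80 °C)

The second chemist's temperature has its place at the tail of a run: alpha's recipe at 6.00 d gives 98.3% at elm's temperature and 99.9% at oak's. Up to 3.00 d the solid reagent dissolved in both flasks, leaving 49.3% of its charge in oak and 49.3% in elm. At 3.00 d catalyst intermediate A, the resting state, held 83.7% of the catalyst in oak and 57.9% in elm.

Now take oak read at 40 h. The pace gives 33.7%, and the simulation gives 33.8%.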